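**Retrosynthetic overview**

1. Target 17 comes from the bis-silyl flavanone 16 by fluoride cleavage of the two aryl silyl ethers.
2. 16 is cut at C2–C3 of ring C. The strategy rests on C2, a benzylic carbon bonded to O1 and to the 4-methoxyphenyl ring, so an O1=C2 oxocarbenium ion forms easily, and on C3, the α-carbon of the C4 ketone on C4a of ring A, which can be held as an enol silane. This leads back to the racemic aryl methyl acetal 15; ring C is the only ring formed.
3. 15 comes from the 2-hydroxyacetophenone 11 by O1-alkylation with the α-chloro ether made from 12, then enol silylation.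
4. 11 carries the fully substituted ring A. It is built on the mirror-symmetric phenol 4 by ortho-bromination, O-(1,1-dimethylallyl)ation and Claisen rearrangement (C8 prenyl), then Stille acetylation (C4a).
5. 4 comes from 2-methylresorcinol 1 by silylation, C–H borylation para to the methyl group and oxidation.

Key step: step 10

Remark: the sense of induction of a given catalyst enantiomer cannot be predicted for this closure, so the enantiomer of the imidodiphosphorimidate catalyst that leads to 2S is assumed to be chosen in a screen.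

**Route**

Step 1
Reactants: 1 2-methylresorcinol
Product: 2 1,3-bis(tert-butyldimethylsilyloxy)-2-methylbenzene
Conditions: TBSCl (2.4 equiv), imidazole (5 equiv), DMF, rt
Reagents that add atoms: tert-butyldimethylsilyl chloride, CC(C)(C)[Si](C)(C)Cl
Why: Imidazole-promoted O-silylation of both phenols is routine, and the two bulky silyloxy groups later leave C5 as the only unhindered C–H for borylation.

Step 2
Reactants: 2 1,3-bis(tert-butyldimethylsilyloxy)-2-methylbenzene
Product: 4 3,5-bis(tert-butyldimethylsilyloxy)-4-methylphenol, via aryl pinacol boronate 3 (not isolated)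
Conditions: [Ir(OMe)(cod)]2 (1.5 mol%), dtbpy (3 mol%), B2pin2 (1.0 equiv), THF, 80 °C; solvent removed; aq KHSO5, acetone, rt, 15 min
Reagents that add atoms: bis(pinacolato)diboron, CC1(C)OB(OC1(C)C)B1OC(C)(C)C(C)(C)O1 (boron of intermediate 3 only); potassium peroxymonosulfate, [K+].[O-]S(=O)(=O)OO (phenol oxygen of 4)
Why: Sterically governed iridium-catalysed C–H borylation should take place only at C5, the one C–H without an ortho substituent (para to the methyl group), and oxidation of the C–B bond in the same pot under slightly acidic conditions should give the phenol while the aryl silyl ethers stay in place.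

Step 3
Reactants: 4 3,5-bis(tert-butyldimethylsilyloxy)-4-methylphenol
Product: 5 2-bromo-3,5-bis(tert-butyldimethylsilyloxy)-4-methylphenol
Conditions: NBS (1.0 equiv, slow addition), CH2Cl2, −78 °C
Reagents that add atoms: N-bromosuccinimide, O=C1CCC(=O)N1Br
Why: Electrophilic aromatic bromination of a phenol whose two ortho positions are equivalent and whose para position is blocked can give only one monobromide, and it is placed before the prenyl alkene exists so that bromoetherification cannot compete.

Step 4
Reactants: 6 2-methylbut-3-en-2-ol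
Product: 7 tert-butyl 2-methylbut-3-en-2-yl carbonate
Conditions: n-BuLi (1.0 equiv), THF, 0 °C; Boc2O, 0 °C to rt
Reagents that add atoms: di-tert-butyl dicarbonate, CC(C)(C)OC(=O)OC(=O)OC(C)(C)C
Why: Acylation of the lithium alkoxide of a tertiary allylic alcohol with Boc2O is a standard preparation of the mixed carbonate that serves as 1,1-dimethylallyl donor.

Step 5
Reactants: 5 2-bromo-3,5-bis(tert-butyldimethylsilyloxy)-4-methylphenol; 7 tert-butyl 2-methylbut-3-en-2-yl carbonate
Product: 8 1-bromo-2-(2-methylbut-3-en-2-yloxy)-4,6-bis(tert-butyldimethylsilyloxy)-5-methylbenzene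
Conditions: Pd(PPh3)4 (5 mol%), THF, 0 °C
Reagents that add atoms: none
Why: In this palladium-catalysed decarboxylative allylic etherification (Tsuji–Trost type) the tert-butoxide released from the carbonate deprotonates the phenol, and the phenoxide should attack the more substituted terminus of the 1,1-dimethylallyl–palladium cation under kinetic control at 0 °C, where the electron-rich C–Br bond does not undergo oxidative addition and no external base endangers the silyl ethers.

Step 6
Reactants: 8 1-bromo-2-(2-methylbut-3-en-2-yloxy)-4,6-bis(tert-butyldimethylsilyloxy)-5-methylbenzene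
Product: 9 2-bromo-3,5-bis(tert-butyldimethylsilyloxy)-4-methyl-6-(3-methylbut-2-enyl)phenol
Conditions: toluene, 110 °C, base-washed glassware
Reagents that add atoms: none
Why: The aromatic Claisen rearrangement ([3,3]) of a 1,1-dimethylallyl aryl ether delivers the normal prenyl group to the only free ortho carbon, since the other ortho position carries bromine and the para position carries the methyl group.

Step 7
Reactants: 9 2-bromo-3,5-bis(tert-butyldimethylsilyloxy)-4-methyl-6-(3-methylbut-2-enyl)phenol
Product: 11 1-[4,6-bis(tert-butyldimethylsilyloxy)-2-hydroxy-5-methyl-3-(3-methylbut-2-enyl)phenyl]ethanone, via 1-ethoxyvinyl arene 10 (not isolated)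
Conditions: tributyl(1-ethoxyvinyl)stannane (1.5 equiv), Pd(t-Bu3P)2 (5 mol%), toluene, 90 °C; then 1 M HCl, THF, 0 °C, 10 min; no fluoride work-up
Reagents that add atoms: tributyl(1-ethoxyvinyl)stannane, C=C(OCC)[Sn](CCCC)(CCCC)CCCC (the two acetyl carbons); water, O (carbonyl oxygen)
Why: A Kosugi–Migita–Stille coupling with an acyl-anion equivalent under neutral conditions, followed by brief hydrolysis of the enol ether, installs the acetyl group without Lewis acid (which would cyclise the ortho-prenyl phenol to a chroman) and without an aryllithium next to a silyloxy group (which would invite O-to-C silyl migration).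

Step 8
Reactants: 11 1-[4,6-bis(tert-butyldimethylsilyloxy)-2-hydroxy-5-methyl-3-(3-methylbut-2-enyl)phenyl]ethanone; 12 4-methoxybenzaldehyde dimethyl acetal
Product: 14 rac-1-[4,6-bis(tert-butyldimethylsilyloxy)-2-[methoxy(4-methoxyphenyl)methoxy]-5-methyl-3-(3-methylbut-2-enyl)phenyl]ethanone, via α-chloro ether 13 (not isolated)
Conditions: 12 (1.3 equiv), AcCl (1.2 equiv), SOCl2 (1 mol%), CH2Cl2, 0 °C to rt, volatiles removed; 11, NaH (1.05 equiv), THF, 0 °C, then 13, −78 to 0 °C; Et3N, aq NaHCO3; Et3N-deactivated silica
Reagents that add atoms: acetyl chloride, CC(=O)Cl (chlorine of intermediate 13 only)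
Why: Exchange of one methoxy group of the acetal for chloride with an acyl chloride gives a very reactive α-chloro ether, which should alkylate the sodium phenoxide on oxygen in a Williamson-type (SN1-like) etherification, because the ring has no free carbon and the phenol is far more acidic than the ketone.

Step 9
Reactants: 14 rac-1-[4,6-bis(tert-butyldimethylsilyloxy)-2-[methoxy(4-methoxyphenyl)methoxy]-5-methyl-3-(3-methylbut-2-enyl)phenyl]ethanone
Product: 15 rac-tert-butyl-[1-[4,6-bis(tert-butyldimethylsilyloxy)-2-[methoxy(4-methoxyphenyl)methoxy]-5-methyl-3-(3-methylbut-2-enyl)phenyl]ethenyloxy]dimethylsilane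
Conditions: KHMDS (1.2 equiv), THF, −78 °C; TBSCl (1.5 equiv), DMPU, −78 to 0 °C; pH 7 buffer; Et3N-deactivated silica
Reagents that add atoms: tert-butyldimethylsilyl chloride, CC(C)(C)[Si](C)(C)Cl
Why: Kinetic deprotonation of the methyl ketone (the only acidic C–H) and O-silylation of the potassium enolate give the enol silane without any Lewis acid that could ionise the acetal and start a racemic closure, and because all silyl groups are the same a silyl shift between the C5 oxygen and the enolate oxygen would lead to the same product.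

Step 10
Reactants: 15 rac-tert-butyl-[1-[4,6-bis(tert-butyldimethylsilyloxy)-2-[methoxy(4-methoxyphenyl)methoxy]-5-methyl-3-(3-methylbut-2-enyl)phenyl]ethenyloxy]dimethylsilane
Product: 16 (2S)-5,7-bis(tert-butyldimethylsilyloxy)-2-(4-methoxyphenyl)-6-methyl-8-(3-methylbut-2-enyl)chroman-4-one
Conditions: confined BINOL-derived imidodiphosphorimidate (3 mol%), presilylated with allyl(tert-butyl)dimethylsilane (6 mol%), toluene, 0.02 M, −78 to −60 °C; Et3N quench
Reagents that add atoms: none
Why: Proposed new method: the silylium ion of the catalyst ion pair should silylate the acetal methoxy oxygen, loss of tert-butyl(methoxy)dimethylsilane should give the planar O1=C2 oxocarbenium ion (stabilised by the 4-methoxyphenyl ring) paired with the chiral anion, and the enol silane carbon C3 should add to C2, after which the silylated C4 carbonyl hands its silyl group back to the anion and the cycle closes. The closest known reaction type is the chiral-counter-anion-directed Mukaiyama-type addition of enol silanes to oxocarbenium ions generated from racemic acetals or α-halo ethers, here transferred to an intramolecular ring-forming case. Ring C closes in a 6-(enolendo)-endo-trig mode, with C3, C4, C4a, C8a, O1 and C2 as ring members. C2 is the only new stereocentre and is set by the confined anion, which covers one face of the planar cation, and since both enantiomers of 15 give the same cation the step is stereoconvergent. The step needs ionisation of the C2–OMe bond and not of the C2–OAr bond, which the substrate should secure because the methoxy oxygen is the only unhindered basic acetal oxygen while the aryl oxygen sits between two ortho substituents; it also needs attack by C3 and not by the C8 prenyl alkene (Prins closure) or by a second molecule, which the much higher nucleophilicity of the enol silane, the six-membered tether, high dilution and low temperature should secure. No base is present, so the flavanone cannot reopen by retro-oxa-Michael reaction once it has formed.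

Step 11
Reactants: 16 (2S)-5,7-bis(tert-butyldimethylsilyloxy)-2-(4-methoxyphenyl)-6-methyl-8-(3-methylbut-2-enyl)chroman-4-one
Product: 17 (2S)-5,7-dihydroxy-2-(4-methoxyphenyl)-6-methyl-8-(3-methylbut-2-enyl)chroman-4-one
Conditions: TBAF (3 equiv), AcOH (3 equiv), THF, 0 °C
Reagents that add atoms: none
Why: Fluoride-mediated cleavage of aryl silyl ethers buffered with acetic acid should free both phenols without forming an enolate, so ring C is not opened and C2 is not scrambled, and without strong acid that could close the prenyl group onto the C7 hydroxyl.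

**Compound list**

1 | 2-methylresorcinol | Cc1c(O)cccc1O | starting material
2 | 1,3-bis(tert-butyldimethylsilyloxy)-2-methylbenzene | Cc1c(O[Si](C)(C)C(C)(C)C)cccc1O[Si](C)(C)C(C)(C)C | intermediate
3 | 2-[3,5-bis(tert-butyldimethylsilyloxy)-4-methylphenyl]-4,4,5,5-tetramethyl-1,3,2-dioxaborolane (not isolated) | Cc1c(O[Si](C)(C)C(C)(C)C)cc(B2OC(C)(C)C(C)(C)O2)cc1O[Si](C)(C)C(C)(C)C | intermediate
4 | 3,5-bis(tert-butyldimethylsilyloxy)-4-methylphenol | Cc1c(O[Si](C)(C)C(C)(C)C)cc(O)cc1O[Si](C)(C)C(C)(C)C | intermediate
5 | 2-bromo-3,5-bis(tert-butyldimethylsilyloxy)-4-methylphenol | Cc1c(O[Si](C)(C)C(C)(C)C)cc(O)c(Br)c1O[Si](C)(C)C(C)(C)C | intermediate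
6 | 2-methylbut-3-en-2-ol | CC(C)(O)C=C | starting material
7 | tert-butyl 2-methylbut-3-en-2-yl carbonate | CC(C)(C)OC(=O)OC(C)(C)C=C | intermediate
8 | 1-bromo-2-(2-methylbut-3-en-2-yloxy)-4,6-bis(tert-butyldimethylsilyloxy)-5-methylbenzene | Cc1c(O[Si](C)(C)C(C)(C)C)cc(OC(C)(C)C=C)c(Br)c1O[Si](C)(C)C(C)(C)C | intermediate
9 | 2-bromo-3,5-bis(tert-butyldimethylsilyloxy)-4-methyl-6-(3-methylbut-2-enyl)phenol | Cc1c(O[Si](C)(C)C(C)(C)C)c(CC=C(C)C)c(O)c(Br)c1O[Si](C)(C)C(C)(C)C | intermediate
10 | 2-(1-ethoxyethenyl)-3,5-bis(tert-butyldimethylsilyloxy)-4-methyl-6-(3-methylbut-2-enyl)phenol (not isolated) | Cc1c(O[Si](C)(C)C(C)(C)C)c(CC=C(C)C)c(O)c(C(=C)OCC)c1O[Si](C)(C)C(C)(C)C | intermediate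
11 | 1-[4,6-bis(tert-butyldimethylsilyloxy)-2-hydroxy-5-methyl-3-(3-methylbut-2-enyl)phenyl]ethanone | CC(=O)c1c(O)c(CC=C(C)C)c(O[Si](C)(C)C(C)(C)C)c(C)c1O[Si](C)(C)C(C)(C)C | intermediate
12 | 4-methoxybenzaldehyde dimethyl acetal | COc1ccc(C(OC)OC)cc1 | starting material
13 | rac-1-[chloro(methoxy)methyl]-4-methoxybenzene (not isolated) | COc1ccc(C(Cl)OC)cc1 | intermediate
14 | rac-1-[4,6-bis(tert-butyldimethylsilyloxy)-2-[methoxy(4-methoxyphenyl)methoxy]-5-methyl-3-(3-methylbut-2-enyl)phenyl]ethanone | COc1ccc(C(OC)Oc2c(C(C)=O)c(O[Si](C)(C)C(C)(C)C)c(C)c(O[Si](C)(C)C(C)(C)C)c2CC=C(C)C)cc1 | intermediate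
15 | rac-tert-butyl-[1-[4,6-bis(tert-butyldimethylsilyloxy)-2-[methoxy(4-methoxyphenyl)methoxy]-5-methyl-3-(3-methylbut-2-enyl)phenyl]ethenyloxy]dimethylsilane (key-step precursor) | COc1ccc(C(OC)Oc2c(C(=C)O[Si](C)(C)C(C)(C)C)c(O[Si](C)(C)C(C)(C)C)c(C)c(O[Si](C)(C)C(C)(C)C)c2CC=C(C)C)cc1 | intermediate
16 | (2S)-5,7-bis(tert-butyldimethylsilyloxy)-2-(4-methoxyphenyl)-6-methyl-8-(3-methylbut-2-enyl)chroman-4-one | COc1ccc([C@@H]2CC(=O)c3c(O[Si](C)(C)C(C)(C)C)c(C)c(O[Si](C)(C)C(C)(C)C)c(CC=C(C)C)c3O2)cc1 | intermediate
17 | (2S)-5,7-dihydroxy-2-(4-methoxyphenyl)-6-methyl-8-(3-methylbut-2-enyl)chroman-4-one (CNP0252391.1) | COc1ccc([C@@H]2CC(=O)c3c(O)c(C)c(O)c(CC=C(C)C)c3O2)cc1 | target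

**Step count**

Total: 11 steps. Longest linear sequence: 10 steps (steps 1, 2, 3, 5, 6, 7, 8, 9, 10, 11 from 1); step 4 is a side branch.

**Steps most likely to fail**

Step 10 (proposed new method). The acetal may ionise at the aryl–oxygen bond instead of the methoxy group, which would lead to an open-chain intermolecular adduct. The ion pair may loosen so that face control is lost, the prenyl alkene may capture the cation, or traces of acid may protodesilylate the enol silane. Fallback with known chemistry, setting out from 11: condensation with N,N-dimethylformamide dimethyl acetal (toluene, 80 °C) should give the enaminone (E)-3-(dimethylamino)-1-[4,6-bis(tert-butyldimethylsilyloxy)-2-hydroxy-5-methyl-3-(3-methylbut-2-enyl)phenyl]prop-2-en-1-one F1. Brief treatment with dilute HCl in CH2Cl2 should close it, with loss of dimethylamine, to 5,7-bis(tert-butyldimethylsilyloxy)-6-methyl-8-(3-methylbut-2-enyl)chromen-4-one F2. Rhodium-catalysed asymmetric 1,4-addition of 4-methoxyphenylboronic acid (Hayashi–Miyaura reaction, chiral diene or bisphosphine ligand, enantiomer chosen for 2S) would then set C2 and bring the route back at 16.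

Step 8. The chelated phenoxide, flanked by two ortho substituents, may alkylate slowly while the very labile chloro ether decomposes, and the mixed acetal may hydrolyse during isolation. Fallback, setting out from 11: Mitsunobu etherification with 4-methoxybenzyl alcohol (PPh3, DIAD, THF) should give the benzyl ether 1-[4,6-bis(tert-butyldimethylsilyloxy)-2-(4-methoxybenzyloxy)-5-methyl-3-(3-methylbut-2-enyl)phenyl]ethanone F3. Oxidation of its benzylic C–H bond with DDQ in CH2Cl2 containing methanol and 2,6-di-tert-butylpyridine, with capture of the cation by methanol, would create the acetal in the last operation and return to the route at 14.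

Step 7. Oxidative addition at the electron-rich C–Br bond between the hydroxyl and a silyloxy group may be slow, and the free phenol may protodestannylate the reagent. Fallback, setting out from 4 with the bromination left out:
- The palladium-catalysed etherification with 7 should give 1-(2-methylbut-3-en-2-yloxy)-3,5-bis(tert-butyldimethylsilyloxy)-4-methylbenzene F4.
- Claisen rearrangement in toluene at 110 °C should give 3,5-bis(tert-butyldimethylsilyloxy)-4-methyl-2-(3-methylbut-2-enyl)phenol F5.
- Magnesium-mediated ortho-formylation (MgCl2, Et3N, paraformaldehyde, Casnati–Skattebøl conditions) at the only free ring position should give 2-hydroxy-4,6-bis(tert-butyldimethylsilyloxy)-5-methyl-3-(3-methylbut-2-enyl)benzaldehyde F6.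
- Addition of MeMgBr (THF, −78 °C) should give rac-2-(1-hydroxyethyl)-3,5-bis(tert-butyldimethylsilyloxy)-4-methyl-6-(3-methylbut-2-enyl)phenol F7.
- Oxidation of the benzylic alcohol with MnO2 in CH2Cl2 comes back to the route at 11.

**Further compounds**

F1 | step 10 | (E)-3-(dimethylamino)-1-[4,6-bis(tert-butyldimethylsilyloxy)-2-hydroxy-5-methyl-3-(3-methylbut-2-enyl)phenyl]prop-2-en-1-one | CN(C)/C=C/C(=O)c1c(O)c(CC=C(C)C)c(O[Si](C)(C)C(C)(C)C)c(C)c1O[Si](C)(C)C(C)(C)C
F2 | step 10 | 5,7-bis(tert-butyldimethylsilyloxy)-6-methyl-8-(3-methylbut-2-enyl)chromen-4-one | O=c1ccoc2c(CC=C(C)C)c(O[Si](C)(C)C(C)(C)C)c(C)c(O[Si](C)(C)C(C)(C)C)c12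
F3 | step 8 | 1-[4,6-bis(tert-butyldimethylsilyloxy)-2-(4-methoxybenzyloxy)-5-methyl-3-(3-methylbut-2-enyl)phenyl]ethanone | COc1ccc(COc2c(C(C)=O)c(O[Si](C)(C)C(C)(C)C)c(C)c(O[Si](C)(C)C(C)(C)C)c2CC=C(C)C)cc1
F4 | step 7 | 1-(2-methylbut-3-en-2-yloxy)-3,5-bis(tert-butyldimethylsilyloxy)-4-methylbenzene | Cc1c(O[Si](C)(C)C(C)(C)C)cc(OC(C)(C)C=C)cc1O[Si](C)(C)C(C)(C)C
F5 | step 7 | 3,5-bis(tert-butyldimethylsilyloxy)-4-methyl-2-(3-methylbut-2-enyl)phenol | Cc1c(O[Si](C)(C)C(C)(C)C)cc(O)c(CC=C(C)C)c1O[Si](C)(C)C(C)(C)C
F6 | step 7 | 2-hydroxy-4,6-bis(tert-butyldimethylsilyloxy)-5-methyl-3-(3-methylbut-2-enyl)benzaldehyde | Cc1c(O[Si](C)(C)C(C)(C)C)c(C=O)c(O)c(CC=C(C)C)c1O[Si](C)(C)C(C)(C)C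
F7 | step 7 | rac-2-(1-hydroxyethyl)-3,5-bis(tert-butyldimethylsilyloxy)-4-methyl-6-(3-methylbut-2-enyl)phenol | Cc1c(O[Si](C)(C)C(C)(C)C)c(C(C)O)c(O)c(CC=C(C)C)c1O[Si](C)(C)C(C)(C)C
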